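The constants separate this flask's catalyst from its chemistry: in both turning steps the catalyst goes in and comes out again, so with a dimer counted as two its total stays at the charge, and its dimerisation can be reckoned on clock time, apart from reagent and substrates.

    reagent + catalyst + right-handed substrate → catalyst + right-handed product (k1 = 0.014 M⁻² s⁻¹)
    reagent + catalyst + left-handed substrate → catalyst + left-handed product (k2 = 0.76 M⁻² s⁻¹)
    reagent ⇌ dormant form (K3 = 0.70, k3 = 3.8 × 10⁻⁴ s⁻¹)
    catalyst + catalyst ⇌ resting dimer (K4 = 230 M⁻¹, k4 = 0.13 M⁻¹ s⁻¹)

left-handed substrate 0.12 M; reagent 0.180 M; catalyst 2.4 mM; right-handed substrate 0.12 M

- catalyst is single-handed; left-handed substrate and right-handed substrate are mirror images of each other, charged as a racemate, each of them at the stated concentration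
- a step written with two of one species runs at k times the square of its concentration and takes two of it each time
- a form made of two catalysts counts as two
- charge of left-handed substrate (flask): 0.12 M

* the form that holds most of the catalyst when 10% of the left-handed substrate and right-handed substrate together are converted (catalyst / resting dimer)
* its share of the catalyst then
* apparent order in reagent when 10% of the left-handed substrate and right-handed substrate together are converted (percent change of the rate of making left-handed product for one percent more reagent charged)

Drawn against time, the share of the charge standing as catalyst starts at 100% and falls at first by 2.25 h⁻¹ of itself. Setting the two directions of the dimerisation equal gives its level, [catalyst] = 1.44 mM, or 60.1% of the charge, which stands above the 39.9% left as resting dimer, so in this flask the curves of the two forms have no crossing and catalyst is the resting state.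

Between start and level the curve has an exact form. Take the gap ratio: [catalyst] minus its level, divided by [catalyst] plus the level plus 2.17 mM. It starts at 0.159 and decays exponentially at the relaxation rate, the dimerisation constant taken 4 times the level plus the dissociation constant, 4.74 h⁻¹. The knee lies near 0.211 h, and the moment asked about, 0.289 h, comes later. The ratio has then shrunk to 0.0406, which gives [catalyst] = 1.66 mM, or 69.0% of the charge.

For the order, compared at equal conversion, [reagent] enters the rate directly with 1. If one percent more reagent brings the moment one percent earlier, the catalyst curve adds its logarithmic slope there, 0.184, making 1.18. This reckoning stops there, and the part it leaves open is the reagent's own drift, since the relaxation half-life of reagent and dormant form, 0.209 h, is shorter than that moment.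

The forecast names catalyst at 69% (64% to 74%) and an order of 1.7 (0.9 to 2), above this reckoning, on the ground that “more reagent gets there sooner with less drift into dormant form and dimer”.

The flask gives catalyst at 69.0% and an order of 1.8. At that moment the resting dimer holds 31.0% of the catalyst, and left-handed product is being made at 0.0500 M h⁻¹. Run on to 0.600 h, the same relaxation rate shrinks the gap ratio to 0.00929, which gives 62.1% of the charge as catalyst, and the flask at that time holds catalyst at 62.1%.

(All constants were drawn at random within sensible limits; the result is computed.)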